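Of the starting material charged, the ochre flask held 44.1% as target at 95 min, and the amber flask held 22.5%. Amber differed from ochre in having 3.00 times the starting material, which made partner its limiting reagent. The next decision was blue, which keeps amber's starting material and raises the partner 3.00 times. I would adopt blue if its share beat ochre's; otherwise I would keep ochre, which spends less of both.

common to all: catalyst 0.00240 M
- ochre: starting material 0.0800 M; partner 0.0800 M
- grey: starting material 0.0480 M; partner 0.0480 M
- green: starting material 0.0800 M; partner 0.0400 M
- amber: starting material 0.240 M; partner 0.0800 M
- blue: starting material 0.240 M; partner 0.240 M; time 95 min

| ochre run: time / min | ochre run: [target] / M | grey run: time / min | grey run: [target] / M | green run: time / min | green run: [target] / M | amber run: time / min | amber run: [target] / M |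
|---|---|---|---|---|---|---|---|
| 3.8 | 0.0054 | 3.8 | 0.0026 | 3.8 | 0.0030 | 3.8 | 0.0102 |
| 8.5 | 0.0113 | 8.5 | 0.0049 | 8.5 | 0.0060 | 8.5 | 0.0198 |
| 19 | 0.0205 | 19 | 0.0094 | 19 | 0.0124 | 19 | 0.0341 |
| 42 | 0.0297 | 42 | 0.0160 | 42 | 0.0190 | 42 | 0.0478 |
| 95 | 0.0353 | 95 | 0.0208 | 95 | 0.0253 | 95 | 0.0541 |

(standard deviation of a reading: 4 × 10⁻⁴ M)

- the power of [partner] that the first rate follows, about the charge of the ochre run; measure it at two percent of starting material made into target
- the power of [starting material] that the first rate follows, about the charge of the ochre run; measure it at two percent of starting material made into target (one fixed amount of target, the same in the runs compared)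
- target in the blue run at 95 min, as a share of the starting material charged

- Overall: starting material + partner -> target, with catalyst as catalyst.
- Constant volume, constant temperature.
- Bound and free are read together.
- "The second partner" is partner.
- An order is taken over about fifteen percent of the charge, up and down.

In ochre, the pace up to the first reading, carried on to 95 min, gives 169% of the charge, so a first pace needs a shorter time to multiply it by. I therefore divided the share at 95 min by the share gained per minute up to the first reading. Ochre gave 24.8 min. This is the coast time, the time a flask would need at its first pace to reach what it holds at 95 min. Green, with half the partner and the same starting material, gave 32.0 min, longer than ochre, so between these two flasks the coast time fell as the partner's power 0.367. Green's first reading carries 13.3% of scatter, so that power is rough.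

Amber gave 20.2 min. Blue has amber's starting material, so I started from amber and changed the partner alone, taking the ochre and green pair as a guide. Their first readings give a partner order of 0.848. Carried to blue's partner, that lifts amber's first pace to my estimate of 0.0284 min⁻¹ of the charge, and my estimate of the coast time for blue is 13.5 min. Their product is 38.2%, below ochre's share, so I decided to keep ochre as the recipe and run blue once for the number.

The forecast, by its own route, gave 0.85 (0.7 to 1) for the partner order, 0.65 (0.45 to 0.85) for the starting-material order, and 38% (31% to 45%) for blue. Its ground was that “All runs stall well short of simple second-order behaviour”.

The simulation gave orders of 0.95 in partner and 0.61 in starting material, and blue held 36.0%, each inside the forecast's range. Blue stayed below ochre's share, so ochre remained the recipe.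

    catalyst + starting material ⇌ catalyst-substrate complex, settled at all times (10.20 L mol⁻¹)
    catalyst-substrate complex + partner ⇌ ternary complex, settled at all times (2.700 L mol⁻¹)
    ternary complex → target + catalyst (6.600 min⁻¹)
    target + partner → side product (0.2226 L mol⁻¹ min⁻¹)
    starting material + partner → target (0.04032 L mol⁻¹ min⁻¹)

At my reckoned first pace, blue's share means a coast time of 12.7 min, shorter than ochre's 24.8 min. The main reason for blue's low share is the loss of target with partner to side product. Without that step, the blue run reached 85.4%, a coast time of 30.1 min at the same first pace.

(The data come from a simulation with made-up constants, noise included.)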